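## The problem

2'-Epi-tuberatolide B (44) consists of a 6-hydroxy-2,8-dimethyl-2H-chromene and a 3-(4-methylpent-3-enyl)furan-2(5H)-one, joined from chromene C2 to lactone C5 by a CH2–CH2–CH=C(CH3)–CH2 chain whose alkene is E. There are two stereocentres: the quaternary C2 (R; it carries O1, a methyl group, C3 and the chain) and the lactone C5 (R), taken here to be the centre inverted relative to tuberatolide B. They lie seven bonds apart across a flexible chain, so neither can direct the other. Each must therefore be set by a reagent or bought within its own fragment, and a convergent union lets the lactone configuration be chosen freely. The chain alkene is trisubstituted, so its geometry should come from a stereospecific addition to an alkyne and not from an olefination. Several groups are fragile: the 4-alkoxyphenol oxidises readily to a quinone; the tertiary, allylic and aryl C2–O1 ether can ionise under acid or ring-open on strong heating or irradiation, which would racemise C2; the butenolide has an acidic C5–H and accepts nucleophiles; and two trisubstituted alkenes rule out strong electrophiles. The feature that opens a short way to the bicycle is the arene itself: O1 on C8a, a free hydroxyl para to it on C6, a methyl on C8, hydrogens on C5 and C7, and C4a bonded to C4 of a cis alkene that runs back through C3 to C2 and O1. This is the pattern left by an alkoxycarbene carbon (C8a), an isopropenyl group (C8, its methyl, C7), one carbon monoxide (C6–OH) and a terminal alkyne (C5, C4a), with the alkyne already tied to the carbene oxygen by the four atoms O1–C2–C3=C4.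

## Retrosynthesis

The phenol is uncovered last, so 44 comes from its silyl ether 43. The first real cut is the sp3–sp2 bond between the chain CH2 and the alkene CH, which leads to alkyl iodide 24 (used as zinc reagent 42) and vinyl iodide 41. Cutting at the alkene itself would require an E-selective trisubstituted olefination, and cutting next to lactone C5 would require creating that stereocentre during the coupling. The chosen cut gives two halves with one stereocentre each and asks only for a Negishi coupling that keeps the alkene geometry and tolerates the butenolide.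

Iodide 24 is reached from alcohol 23, silyl ether 22 and phenol 21 by functional-group changes. The aryl silyl group in 22 is chosen to survive the acidic removal of the alkyl silyl group and to leave under buffered fluoride at the end.

The central cut is made in 21 across C8a–C4a, C5–C6 and C6–C7, which leads back to the chromium carbene complex 19. The neighbouring cuts (O1–C2 or C4–C4a) keep a preformed arene and close only the pyran. This cut removes both rings, leaves an acyclic precursor with one stereocentre, and lets the mechanism place every arene substituent. The forward reaction must insert the tethered alkyne, then CO, and electrocyclise onto the isopropenyl CH2 without ionising the tertiary allylic C2–O bond.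

Complex 19 is cut at the C8a–O1 bond into acyl chromate salt 17 and enynol 12. Salt 17 comes from 2-bromopropene 13 and Cr(CO)6 14. The C2–O bond is not involved, so the configuration of 12 passes unchanged into 19. The demand is that a tertiary hydroxyl attacks an activated carbene carbon.

Enynol 12 is cut between the alkene and the alkyne into (Z)-vinyl iodide 9 and ethynylmagnesium bromide 10. Iodide 9 comes from iodoalkynol 8 by syn hydrogen transfer, and 8 from epoxy chloride 6 by base-induced fragmentation. Making the cis alkene by reducing an alkyne is more dependable than a Z-selective olefination beside a quaternary carbon.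

Epoxy chloride 6 comes from epoxy alcohol 5, which comes from allylic alcohol 4 by Sharpless epoxidation; this is where C2 is set. Alcohol 4 comes from alkyne 1 by carboalumination, which fixes the E geometry that the epoxidation needs.

Butenolide 41 comes from sulfide 39 (through sulfoxide 40), which comes from lactone 36 and bromide 37; 36 comes from epoxide 32 and acid 33. This sulfur-based lactone route never touches the C5–O bond. It should form the ring double bond without base at C5.

Epoxide 32 comes from chlorohydrin 31, alkynol 29 and silyl alkyne 28, and so from (R)-epichlorohydrin 25 and trimethylsilylacetylene 26. The lactone stereocentre is bought, and the choice of epichlorohydrin enantiomer decides which lactone epimer is made. Carboalumination of 29 sets the E vinyl iodide.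

## Roads not taken

Alternative 1: The cut is the O1–C2 bond, with the C3=C4 alkene introduced afterwards. In the forward key step, acid makes the phenol of epoxide A1 attack the tertiary epoxide carbon in 6-endo mode with inversion to give chroman-3-ol A2; dehydration towards the benzylic C4 then gives the chromene.
- Merits: every step has close precedent; the arene comes from a cheap hydroquinone; the stereocentre comes from a catalytic asymmetric epoxidation; the tertiary carbon favours 6-endo opening.
- Weak points: the arene must be C-alkylated at one defined position by an allylic electrophile; inversion at a tertiary carbon under acid has carbocation character and can erode the enantiomeric purity; the C3 hydroxyl is introduced only to be removed; the dehydration must spare the C2–O1 ether.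
- Comparison: in precedent, and probably in step count to the stage of 22, this road is ahead. The chosen plan sets against it that no bond to C2 changes after the epoxidation, that no arene regiochemistry has to be controlled, and that both rings form in one step.

Alternative 2: The cut is the lactone O1–C5 bond on the complete carbon skeleton. In the forward key step AgNO3 cycloisomerises allenoic acid A3 by 5-endo attack of the carboxylate, with transfer of axial to central chirality, to give A4, the silyl ether of the target.
- Merits: the most base-sensitive ring and its stereocentre are made last under nearly neutral conditions; the step is atom-economic; either lactone epimer follows from the allene configuration.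
- Weak points: it addresses only the butenolide and leaves the chromene open; A3 must be made enantioenriched with the whole chromene chain attached, in practice from an enantioenriched propargylic alcohol derivative, so the stereochemical problem only moves back one step; allenes can racemise under silver ion; the sequence is linear.
- Comparison: for the butenolide alone this road is as good as or better than the sulfoxide route, because it needs no strong base and no oxidant near the alkenes. The chosen plan sets against it convergence, a purchased stereocentre in 25, and butenolide chemistry worked out on the small fragment 41.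

Alternative 3: The cut is C4–C4a. In the forward key step Ph3PAuNTf2 activates the terminal alkyne of aryl propargyl ether A5 and the free ortho carbon attacks in 6-endo-dig mode to give A6, which is the same compound as 22.
- Merits: it uses the same Sharpless-derived tertiary alcohol series; it needs neither the cis enyne nor chromium; it is catalytic and mild; the methyl group blocks the other ortho position; no bond to C2 changes.
- Weak points: the chiral tertiary aryl ether cannot be made by copper-catalysed propargylation, which passes through planar intermediates, so a nucleophilic aromatic substitution on an activated fluoroarene and a later change of the activating group into the phenol are required; the cationic gold catalyst can ionise the tertiary propargylic ether or open the Claisen-type pathway through an achiral dienone, either of which would erode C2.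
- Comparison: this road is shorter (about five steps from 6 to 22 against seven) and rests on known reaction types, so in practical terms it is the stronger one, and it is held as a fallback below. The chosen plan sets against it that the arene is assembled with its substituents placed by mechanism, that two rings and three C–C bonds form in one operation, and that it would establish the benzannulation with an unsaturated oxygen tether.

Key step: step 9

Assumption: silyl ether 1 is bought (it is otherwise one silylation from but-3-yn-1-ol), and all organometallic steps are run under argon in dry solvents.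

## Steps

Step 1
Reactants: 1 tert-butyl(but-3-yn-1-yloxy)dimethylsilane
Product: 4 (2E)-5-{[tert-butyl(dimethyl)silyl]oxy}-3-methylpent-2-en-1-ol, via alkenylalane 2 (not isolated), via lithium alkenylaluminate 3 (not isolated)
Conditions: AlMe3, Cp2ZrCl2 (20 mol %), CH2Cl2, 0 °C to rt; n-BuLi, THF, −78 °C; (CH2O)n, −78 °C to rt
Reagents that add atoms: trimethylaluminium C[Al](C)C; paraformaldehyde (as formaldehyde) C=O
Why: Negishi zirconium-catalysed carboalumination adds methyl and aluminium syn across the terminal alkyne with the metal on the terminal carbon. The aluminate is hydroxymethylated with retention, so the E alcohol with methyl cis to CH2OH should result.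

Step 2
Reactants: 4 (2E)-5-{[tert-butyl(dimethyl)silyl]oxy}-3-methylpent-2-en-1-ol
Product: 5 [(2R,3R)-3-(2-{[tert-butyl(dimethyl)silyl]oxy}ethyl)-3-methyloxiran-2-yl]methanol
Conditions: Ti(OiPr)4 (10 mol %), D-(−)-diethyl tartrate (12 mol %), tBuOOH, 4 Å MS, CH2Cl2, −20 °C
Reagents that add atoms: tert-butyl hydroperoxide CC(C)(C)OO
Why: Sharpless asymmetric epoxidation; the D-(−)-tartrate ligand directs oxygen to the face that gives the (2R,3R) epoxide, the mirror image of the series obtained from such E alcohols with the L-(+)-ligand. The quaternary carbon set here becomes C2 of the chromene.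

Step 3
Reactants: 5 [(2R,3R)-3-(2-{[tert-butyl(dimethyl)silyl]oxy}ethyl)-3-methyloxiran-2-yl]methanol
Product: 6 tert-butyl{2-[(2R,3S)-3-(chloromethyl)-2-methyloxiran-2-yl]ethoxy}dimethylsilane
Conditions: PPh3, CCl4, NaHCO3, 75 °C
Reagents that add atoms: tetrachloromethane ClC(Cl)(Cl)Cl
Why: Appel chlorination of the primary alcohol under neutral conditions leaves the epoxide and silyl ether alone; only the descriptor of the CH carbon changes, not its geometry.

Step 4
Reactants: 6 tert-butyl{2-[(2R,3S)-3-(chloromethyl)-2-methyloxiran-2-yl]ethoxy}dimethylsilane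
Product: 8 (3R)-5-{[tert-butyl(dimethyl)silyl]oxy}-1-iodo-3-methylpent-1-yn-3-ol, via dilithium alkynolate 7 (not isolated)
Conditions: n-BuLi (3.1 equiv), THF, −40 °C; I2, −78 to 0 °C
Reagents that add atoms: iodine [I][I]
Why: Base-induced fragmentation of a 2,3-epoxy chloride (deprotonation next to chlorine, epoxide opening, dehydrochlorination) gives the tertiary propargylic alkoxide. The quaternary C–O bond is not broken, so the configuration is kept, and the lithium acetylide is iodinated in the same flask.

Step 5
Reactants: 8 (3R)-5-{[tert-butyl(dimethyl)silyl]oxy}-1-iodo-3-methylpent-1-yn-3-ol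
Product: 9 (1Z,3R)-5-{[tert-butyl(dimethyl)silyl]oxy}-1-iodo-3-methylpent-1-en-3-ol
Conditions: 2-nitrobenzenesulfonyl hydrazide, Et3N, THF/iPrOH, rt
Reagents that add atoms: none
Why: Diimide reduction delivers two hydrogens syn to the iodoalkyne, which should give the (Z)-iodoalkene; the hindered iodoalkene is reduced further only slowly.

Step 6
Reactants: 9 (1Z,3R)-5-{[tert-butyl(dimethyl)silyl]oxy}-1-iodo-3-methylpent-1-en-3-ol; 10 ethynylmagnesium bromide
Product: 12 (3R,4Z)-1-{[tert-butyl(dimethyl)silyl]oxy}-3-methylhept-4-en-6-yn-3-ol, via ethynylzinc bromide 11 (not isolated)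
Conditions: 10 (3 equiv), ZnBr2, THF, 0 °C; then 9, Pd(PPh3)4 (5 mol %), rt
Reagents that add atoms: none
Why: Negishi alkynylation; ethynylzinc bromide couples with the alkenyl iodide under zerovalent palladium with retention of the Z geometry and gives the terminal enyne directly. One equivalent of reagent is consumed by the tertiary hydroxyl.

Step 7
Reactants: 13 2-bromopropene; 14 hexacarbonylchromium
Product: 17 tetramethylammonium pentacarbonyl(2-methyl-1-oxidoprop-2-en-1-ylidene)chromate, via isopropenyllithium 15 (not isolated), via lithium acylchromate 16 (not isolated)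
Conditions: t-BuLi (2 equiv), THF, −78 °C; Cr(CO)6, −78 °C to rt; Me4NBr, H2O
Reagents that add atoms: tetramethylammonium bromide C[N+](C)(C)C.[Br-]
Why: Fischer carbene synthesis, first half: bromine–lithium exchange, addition of the alkenyllithium to a CO ligand, and cation exchange to the storable ammonium acylate.

Step 8
Reactants: 17 tetramethylammonium pentacarbonyl(2-methyl-1-oxidoprop-2-en-1-ylidene)chromate; 12 (3R,4Z)-1-{[tert-butyl(dimethyl)silyl]oxy}-3-methylhept-4-en-6-yn-3-ol
Product: 19 pentacarbonyl[1-{[(3R,4Z)-1-{[tert-butyl(dimethyl)silyl]oxy}-3-methylhept-4-en-6-yn-3-yl]oxy}-2-methylprop-2-en-1-ylidene]chromium, via acetoxycarbene complex 18 (not isolated)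
Conditions: 17 (2.5 equiv), AcBr (2.5 equiv), CH2Cl2, −40 °C; then 12, −40 to −15 °C; filtration through SiO2 at −20 °C
Reagents that add atoms: none
Why: Proposed new method: O-acylation of 17 gives the acetoxycarbene 18, which is strongly electrophilic at the carbene carbon; the neutral tertiary hydroxyl of 12 should add there and expel acetate, and 18 is used in excess and cold because it decomposes on warming, while avoiding an alkoxide keeps the isopropenyl group free of conjugate addition. The closest known reaction type is the alcoholysis of acyloxycarbene complexes by primary and hindered secondary alcohols; a tertiary alcohol has not been shown, and since the C–O bond of the carbinol is not broken the configuration is kept.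

Step 9
Reactants: 19 pentacarbonyl[1-{[(3R,4Z)-1-{[tert-butyl(dimethyl)silyl]oxy}-3-methylhept-4-en-6-yn-3-yl]oxy}-2-methylprop-2-en-1-ylidene]chromium
Product: 21 (2R)-2-(2-{[tert-butyl(dimethyl)silyl]oxy}ethyl)-2,8-dimethyl-2H-chromen-6-ol, via tricarbonylchromium arene complex 20 (not isolated)
Conditions: THF (0.01 M), 50 °C; then air, EtOAc, rt
Reagents that add atoms: none
Why: Proposed new method: loss of one CO from 19 lets the tethered alkyne coordinate and insert into the Cr=C bond; the four-atom O1–C2–C3=C4 tether forces the internal alkyne carbon C4a onto the carbene carbon C8a (6-exo-dig with respect to the alkyne, closing the pyran) and leaves the new carbene on C5. CO insertion at C5 gives a dienylketene (C5–C6), which closes the carbocycle by 6π electrocyclisation onto the isopropenyl CH2 (C6–C7) and tautomerises to the phenol, formed first as its Cr(CO)3 complex 20 and released by air. The closest known reaction type is the intramolecular Dötz benzannulation of alkynes tethered through the carbene oxygen by saturated chains on primary or secondary alkoxy groups; a cis-alkene tether on a tertiary alkoxy group has not been used. No stereocentre is created, and C2 keeps all four of its bonds. The step needs C4a to bond next to C8a, the reverse of the intermolecular preference, and the tether allows nothing else. It needs CO insertion to win over five-ring formation, which chromium, an alkenyl carbene and THF favour, and it needs C8 and C5 cis on the C8a=C4a bond, which the new pyran ring enforces. High dilution should suppress intermolecular alkyne insertion, and the moderate temperature guards against ionisation of the tertiary allylic C2–O bond.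

Step 10
Reactants: 21 (2R)-2-(2-{[tert-butyl(dimethyl)silyl]oxy}ethyl)-2,8-dimethyl-2H-chromen-6-ol
Product: 22 tert-butyl(dimethyl){2-[(2R)-2,8-dimethyl-6-{[tri(propan-2-yl)silyl]oxy}-2H-chromen-2-yl]ethoxy}silane
Conditions: iPr3SiCl, imidazole, DMF, rt
Reagents that add atoms: chlorotri(propan-2-yl)silane CC(C)[Si](Cl)(C(C)C)C(C)C
Why: Silylation of the phenol protects the oxidation-prone 4-alkoxyphenol and removes the acidic proton before the organozinc step.

Step 11
Reactants: 22 tert-butyl(dimethyl){2-[(2R)-2,8-dimethyl-6-{[tri(propan-2-yl)silyl]oxy}-2H-chromen-2-yl]ethoxy}silane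
Product: 23 2-[(2R)-2,8-dimethyl-6-{[tri(propan-2-yl)silyl]oxy}-2H-chromen-2-yl]ethan-1-ol
Conditions: camphorsulfonic acid (10 mol %), MeOH/CH2Cl2, 0 °C
Reagents that add atoms: none
Why: Acid-catalysed methanolysis cleaves a primary alkyl silyl ether much faster than a bulky aryl silyl ether, and catalytic acid at 0 °C should not ionise the chromene.

Step 12
Reactants: 23 2-[(2R)-2,8-dimethyl-6-{[tri(propan-2-yl)silyl]oxy}-2H-chromen-2-yl]ethan-1-ol
Product: 24 {[(2R)-2-(2-iodoethyl)-2,8-dimethyl-2H-chromen-6-yl]oxy}tri(propan-2-yl)silane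
Conditions: I2, PPh3, imidazole, CH2Cl2, 0 °C to rt
Reagents that add atoms: iodine [I][I]
Why: Appel-type iodination of the primary alcohol under buffered conditions; the stereocentre is two carbons away and not involved.

Step 13
Reactants: 25 (R)-epichlorohydrin; 26 ethynyl(trimethyl)silane
Product: 28 (2R)-1-chloro-5-(trimethylsilyl)pent-4-yn-2-ol, via lithium trimethylsilylacetylide 27 (not isolated)
Conditions: 26, n-BuLi, THF, −78 °C; BF3·OEt2; then 25, −78 °C
Reagents that add atoms: none
Why: Yamaguchi–Hirao alkynylation; the acetylide opens the BF3-activated epoxide at its CH2 terminus, so the stereocentre is untouched and the chloride is kept for later ring closure.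

Step 14
Reactants: 28 (2R)-1-chloro-5-(trimethylsilyl)pent-4-yn-2-ol
Product: 29 (2R)-1-chloropent-4-yn-2-ol
Conditions: Bu4NF, AcOH, THF, 0 °C
Reagents that add atoms: none
Why: Fluoride-induced protodesilylation of the alkynylsilane; the acetic acid buffer keeps the chlorohydrin from closing to a volatile epoxide.

Step 15
Reactants: 29 (2R)-1-chloropent-4-yn-2-ol
Product: 31 (2R,4E)-1-chloro-5-iodo-4-methylpent-4-en-2-ol, via alkenylalane 30 (not isolated)
Conditions: AlMe3 (3 equiv), Cp2ZrCl2 (25 mol %), CH2Cl2, 0 °C to rt; I2, THF, −30 °C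
Reagents that add atoms: trimethylaluminium C[Al](C)C; iodine [I][I]
Why: Negishi carboalumination of a homopropargylic alcohol as its aluminium alkoxide, followed by iodinolysis with retention; syn addition fixes the E vinyl iodide that becomes the chain alkene.

Step 16
Reactants: 31 (2R,4E)-1-chloro-5-iodo-4-methylpent-4-en-2-ol
Product: 32 (2R)-2-[(2E)-3-iodo-2-methylprop-2-en-1-yl]oxirane
Conditions: K2CO3, MeOH, rt
Reagents that add atoms: none
Why: Intramolecular Williamson closure of the chlorohydrin; the oxygen-bearing stereocentre is the nucleophile, so its configuration is kept.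

Step 17
Reactants: 32 (2R)-2-[(2E)-3-iodo-2-methylprop-2-en-1-yl]oxirane; 33 (phenylsulfanyl)acetic acid
Product: 36 (5R)-5-[(2E)-3-iodo-2-methylprop-2-en-1-yl]-3-(phenylsulfanyl)oxolan-2-one, via dilithiated acid 34 (not isolated), via hydroxy acid 35 (not isolated)
Conditions: 33, LiN(iPr)2 (2.1 equiv), THF, −78 to 0 °C; then 32, 0 °C to rt; TsOH (cat.), toluene, rt
Reagents that add atoms: none
Why: The sulfur-stabilised dianion opens the terminal epoxide at CH2 and the γ-hydroxy acid lactonises under acid, as in the standard route to α-sulfenyl γ-lactones. The C5–O bond is not touched, and the mixture at C3 is of no consequence.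

Step 18
Reactants: 36 (5R)-5-[(2E)-3-iodo-2-methylprop-2-en-1-yl]-3-(phenylsulfanyl)oxolan-2-one; 37 5-bromo-2-methylpent-2-ene
Product: 39 (5R)-5-[(2E)-3-iodo-2-methylprop-2-en-1-yl]-3-(4-methylpent-3-en-1-yl)-3-(phenylsulfanyl)oxolan-2-one, via lithium enolate 38 (not isolated)
Conditions: LiN(SiMe3)2, THF/HMPA, −78 °C; then 37, Bu4NI (cat.), −78 °C to rt
Reagents that add atoms: none
Why: Alkylation of a sulfur-stabilised lactone enolate with a primary halide; the amide base does not exchange with the vinyl iodide, and C3 becomes sp2 in the next step.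

Step 19
Reactants: 39 (5R)-5-[(2E)-3-iodo-2-methylprop-2-en-1-yl]-3-(4-methylpent-3-en-1-yl)-3-(phenylsulfanyl)oxolan-2-one
Product: 41 (5R)-5-[(2E)-3-iodo-2-methylprop-2-en-1-yl]-3-(4-methylpent-3-en-1-yl)furan-2(5H)-one, via sulfoxide 40 (not isolated)
Conditions: mCPBA (1.0 equiv), CH2Cl2, −78 °C; then toluene, NaHCO3, 110 °C
Reagents that add atoms: none
Why: Sulfide oxidation at −78 °C is much faster than alkene epoxidation, and thermal syn elimination of the sulfoxide towards the ring CH2 should give the conjugated butenolide without base at C5.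

Step 20
Reactants: 24 {[(2R)-2-(2-iodoethyl)-2,8-dimethyl-2H-chromen-6-yl]oxy}tri(propan-2-yl)silane; 41 (5R)-5-[(2E)-3-iodo-2-methylprop-2-en-1-yl]-3-(4-methylpent-3-en-1-yl)furan-2(5H)-one
Product: 43 (5R)-5-{(2E)-5-[(2R)-2,8-dimethyl-6-{[tri(propan-2-yl)silyl]oxy}-2H-chromen-2-yl]-2-methylpent-2-en-1-yl}-3-(4-methylpent-3-en-1-yl)furan-2(5H)-one, via alkylzinc iodide 42 (not isolated)
Conditions: 24, Zn dust (activated with BrCH2CH2Br and Me3SiCl), LiCl, THF, 40 °C; then 41, Pd(dppf)Cl2 (5 mol %), THF/NMP, rt
Reagents that add atoms: none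
Why: Negishi sp3–sp2 coupling; zinc inserts into the primary iodide, and the alkylzinc tolerates the lactone and silyl ether. The divalent palladium precatalyst is reduced in the flask and couples with retention of the E geometry.

Step 21
Reactants: 43 (5R)-5-{(2E)-5-[(2R)-2,8-dimethyl-6-{[tri(propan-2-yl)silyl]oxy}-2H-chromen-2-yl]-2-methylpent-2-en-1-yl}-3-(4-methylpent-3-en-1-yl)furan-2(5H)-one
Product: 44 (5R)-5-{(2E)-5-[(2R)-6-hydroxy-2,8-dimethyl-2H-chromen-2-yl]-2-methylpent-2-en-1-yl}-3-(4-methylpent-3-en-1-yl)furan-2(5H)-one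
Conditions: Bu4NF, AcOH, THF, 0 °C
Reagents that add atoms: none
Why: Fluoride cleaves the aryl silyl ether quickly, and the acetic acid buffer should prevent epimerisation at the butenolide C5.

## Compound list

1 | tert-butyl(but-3-yn-1-yloxy)dimethylsilane | C#CCCO[Si](C)(C)C(C)(C)C | starting material
2 | [(1E)-4-{[tert-butyl(dimethyl)silyl]oxy}-2-methylbut-1-en-1-yl]dimethylaluminium (formed in the flask) | C[Al](C)/C=C(\C)CCO[Si](C)(C)C(C)(C)C | intermediate
3 | lithium butyl[(1E)-4-{[tert-butyl(dimethyl)silyl]oxy}-2-methylbut-1-en-1-yl]dimethylaluminate (formed in the flask) | [Li+].CCCC[Al-](C)(C)/C=C(\C)CCO[Si](C)(C)C(C)(C)C | intermediate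
4 | (2E)-5-{[tert-butyl(dimethyl)silyl]oxy}-3-methylpent-2-en-1-ol | CC(C)(C)[Si](C)(C)OCC/C(C)=C/CO | intermediate
5 | [(2R,3R)-3-(2-{[tert-butyl(dimethyl)silyl]oxy}ethyl)-3-methyloxiran-2-yl]methanol | CC(C)(C)[Si](C)(C)OCC[C@@]1(C)O[C@@H]1CO | intermediate
6 | tert-butyl{2-[(2R,3S)-3-(chloromethyl)-2-methyloxiran-2-yl]ethoxy}dimethylsilane | CC(C)(C)[Si](C)(C)OCC[C@@]1(C)O[C@@H]1CCl | intermediate
7 | dilithium salt of (3R)-5-{[tert-butyl(dimethyl)silyl]oxy}-3-methylpent-1-yn-3-ol, lithiated at oxygen and at the alkyne terminus (formed in the flask) | CC(C)(C)[Si](C)(C)OCC[C@](O[Li])(C)C#C[Li] | intermediate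
8 | (3R)-5-{[tert-butyl(dimethyl)silyl]oxy}-1-iodo-3-methylpent-1-yn-3-ol | CC(C)(C)[Si](C)(C)OCC[C@](O)(C)C#CI | intermediate
9 | (1Z,3R)-5-{[tert-butyl(dimethyl)silyl]oxy}-1-iodo-3-methylpent-1-en-3-ol | CC(C)(C)[Si](C)(C)OCC[C@](O)(C)/C=C\I | intermediate
10 | ethynylmagnesium bromide | C#C[Mg]Br | starting material
11 | ethynylzinc bromide (formed in the flask) | C#C[Zn]Br | intermediate
12 | (3R,4Z)-1-{[tert-butyl(dimethyl)silyl]oxy}-3-methylhept-4-en-6-yn-3-ol | CC(C)(C)[Si](C)(C)OCC[C@](O)(C)/C=C\C#C | intermediate
13 | 2-bromopropene | C=C(C)Br | starting material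
14 | hexacarbonylchromium | O=C=[Cr](=C=O)(=C=O)(=C=O)(=C=O)=C=O | starting material
15 | isopropenyllithium (formed in the flask) | [Li]C(C)=C | intermediate
16 | lithium pentacarbonyl(2-methyl-1-oxidoprop-2-en-1-ylidene)chromate (formed in the flask) | [Li+].[O-]C(C(C)=C)=[Cr](=C=O)(=C=O)(=C=O)(=C=O)=C=O | intermediate
17 | tetramethylammonium pentacarbonyl(2-methyl-1-oxidoprop-2-en-1-ylidene)chromate | C[N+](C)(C)C.[O-]C(C(C)=C)=[Cr](=C=O)(=C=O)(=C=O)(=C=O)=C=O | intermediate
18 | pentacarbonyl[1-(acetyloxy)-2-methylprop-2-en-1-ylidene]chromium (formed in the flask) | CC(=O)OC(C(C)=C)=[Cr](=C=O)(=C=O)(=C=O)(=C=O)=C=O | intermediate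
19 | pentacarbonyl[1-{[(3R,4Z)-1-{[tert-butyl(dimethyl)silyl]oxy}-3-methylhept-4-en-6-yn-3-yl]oxy}-2-methylprop-2-en-1-ylidene]chromium | CC(C)(C)[Si](C)(C)OCC[C@](OC(C(C)=C)=[Cr](=C=O)(=C=O)(=C=O)(=C=O)=C=O)(C)/C=C\C#C | intermediate
20 | tricarbonylchromium complex of 21, bound through the six carbons of the benzene ring (formed in the flask; drawn as two parts) | CC(C)(C)[Si](C)(C)OCC[C@]2(C)C=Cc3cc(O)cc(C)c3O2.[Cr](=C=O)(=C=O)=C=O | intermediate
21 | (2R)-2-(2-{[tert-butyl(dimethyl)silyl]oxy}ethyl)-2,8-dimethyl-2H-chromen-6-ol | CC(C)(C)[Si](C)(C)OCC[C@]2(C)C=Cc3cc(O)cc(C)c3O2 | intermediate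
22 | tert-butyl(dimethyl){2-[(2R)-2,8-dimethyl-6-{[tri(propan-2-yl)silyl]oxy}-2H-chromen-2-yl]ethoxy}silane | CC(C)(C)[Si](C)(C)OCC[C@]2(C)C=Cc3cc(O[Si](C(C)C)(C(C)C)C(C)C)cc(C)c3O2 | intermediate
23 | 2-[(2R)-2,8-dimethyl-6-{[tri(propan-2-yl)silyl]oxy}-2H-chromen-2-yl]ethan-1-ol | OCC[C@]2(C)C=Cc3cc(O[Si](C(C)C)(C(C)C)C(C)C)cc(C)c3O2 | intermediate
24 | {[(2R)-2-(2-iodoethyl)-2,8-dimethyl-2H-chromen-6-yl]oxy}tri(propan-2-yl)silane | ICC[C@]2(C)C=Cc3cc(O[Si](C(C)C)(C(C)C)C(C)C)cc(C)c3O2 | intermediate
25 | (R)-epichlorohydrin, (2R)-2-(chloromethyl)oxirane | ClC[C@H]1CO1 | starting material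
26 | ethynyl(trimethyl)silane | C#C[Si](C)(C)C | starting material
27 | lithium (trimethylsilyl)acetylide (formed in the flask) | [Li]C#C[Si](C)(C)C | intermediate
28 | (2R)-1-chloro-5-(trimethylsilyl)pent-4-yn-2-ol | ClC[C@@H](CC#C[Si](C)(C)C)O | intermediate
29 | (2R)-1-chloropent-4-yn-2-ol | ClC[C@@H](CC#C)O | intermediate
30 | dimethylaluminium (2R,4E)-1-chloro-5-(dimethylalumanyl)-4-methylpent-4-en-2-olate (formed in the flask) | ClC[C@@H](C/C(C)=C/[Al](C)C)O[Al](C)C | intermediate
31 | (2R,4E)-1-chloro-5-iodo-4-methylpent-4-en-2-ol | ClC[C@@H](C/C(C)=C/I)O | intermediate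
32 | (2R)-2-[(2E)-3-iodo-2-methylprop-2-en-1-yl]oxirane | C1[C@@H](C/C(C)=C/I)O1 | intermediate
33 | (phenylsulfanyl)acetic acid | OC(=O)CSc1ccccc1 | starting material
34 | dilithium salt of (phenylsulfanyl)acetic acid, lithiated at oxygen and at C2 (formed in the flask) | [Li]OC(=O)C([Li])Sc1ccccc1 | intermediate
35 | (4R,6E)-4-hydroxy-7-iodo-6-methyl-2-(phenylsulfanyl)hept-6-enoic acid, both C2 epimers (formed in the flask) | OC(=O)C(Sc1ccccc1)C[C@H](O)C/C(C)=C/I | intermediate
36 | (5R)-5-[(2E)-3-iodo-2-methylprop-2-en-1-yl]-3-(phenylsulfanyl)oxolan-2-one, both C3 epimers | c1ccccc1SC1C[C@@H](C/C(C)=C/I)OC1=O | intermediate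
37 | 5-bromo-2-methylpent-2-ene | CC(C)=CCCBr | starting material
38 | lithium enolate of 36 (formed in the flask) | [Li]OC1=C(Sc2ccccc2)C[C@@H](C/C(C)=C/I)O1 | intermediate
39 | (5R)-5-[(2E)-3-iodo-2-methylprop-2-en-1-yl]-3-(4-methylpent-3-en-1-yl)-3-(phenylsulfanyl)oxolan-2-one, both C3 epimers | CC(C)=CCCC1(Sc2ccccc2)C[C@@H](C/C(C)=C/I)OC1=O | intermediate
40 | (5R)-5-[(2E)-3-iodo-2-methylprop-2-en-1-yl]-3-(4-methylpent-3-en-1-yl)-3-(phenylsulfinyl)oxolan-2-one (formed in the flask) | CC(C)=CCCC1(S(=O)c2ccccc2)C[C@@H](C/C(C)=C/I)OC1=O | intermediate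
41 | (5R)-5-[(2E)-3-iodo-2-methylprop-2-en-1-yl]-3-(4-methylpent-3-en-1-yl)furan-2(5H)-one | CC(C)=CCCC1=C[C@@H](C/C(C)=C/I)OC1=O | intermediate
42 | {2-[(2R)-2,8-dimethyl-6-{[tri(propan-2-yl)silyl]oxy}-2H-chromen-2-yl]ethyl}zinc iodide (formed in the flask) | I[Zn]CC[C@]2(C)C=Cc3cc(O[Si](C(C)C)(C(C)C)C(C)C)cc(C)c3O2 | intermediate
43 | (5R)-5-{(2E)-5-[(2R)-2,8-dimethyl-6-{[tri(propan-2-yl)silyl]oxy}-2H-chromen-2-yl]-2-methylpent-2-en-1-yl}-3-(4-methylpent-3-en-1-yl)furan-2(5H)-one | CC(C)=CCCC1=C[C@@H](C/C(C)=C/CC[C@]2(C)C=Cc3cc(O[Si](C(C)C)(C(C)C)C(C)C)cc(C)c3O2)OC1=O | intermediate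
44 | 2'-epi-tuberatolide B, (5R)-5-{(2E)-5-[(2R)-6-hydroxy-2,8-dimethyl-2H-chromen-2-yl]-2-methylpent-2-en-1-yl}-3-(4-methylpent-3-en-1-yl)furan-2(5H)-one | CC(C)=CCCC1=C[C@@H](C/C(C)=C/CC[C@]2(C)C=Cc3cc(O)cc(C)c3O2)OC1=O | target

## Step count and least certain steps

Total: 21 steps. Longest linear sequence: 13 steps (steps 1–6, 8–12, 20 and 21, from 1). The carbene salt takes one step (7) and the butenolide fragment seven (13–19).

**Step 9 (key step, proposed new method).** The most likely failure is that the chromium vinylcarbene formed by alkyne insertion closes without taking up CO, or that the tertiary allylic C2–O bond of the electron-poor alkoxycarbene ionises before CO is lost; either would consume 19 without forming the arene. The fallback uses known reactions, sets out from vinyl iodide 9 and returns at 21.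
- 4-Fluoro-3-methylbenzaldehyde is protected as 2-(4-fluoro-3-methylphenyl)-1,3-dioxolane F1 (ethylene glycol, TsOH).
- F1 is lithiated ortho to fluorine (s-BuLi, THF, −78 °C), borylated with B(OiPr)3 and hydrolysed with aqueous HCl to (2-fluoro-5-formyl-3-methylphenyl)boronic acid F2.
- Suzuki–Miyaura coupling of F2 with 9 (Pd(PPh3)4, K3PO4, dioxane/H2O) should give, with retention, 4-fluoro-3-[(1Z,3R)-5-{[tert-butyl(dimethyl)silyl]oxy}-3-hydroxy-3-methylpent-1-en-1-yl]-5-methylbenzaldehyde F3.
- The tertiary alkoxide (KN(SiMe3)2, DMF, 0 °C to rt) displaces the fluoride para to the formyl group in an intramolecular nucleophilic aromatic substitution to give (2R)-2-(2-{[tert-butyl(dimethyl)silyl]oxy}ethyl)-2,8-dimethyl-2H-chromene-6-carbaldehyde F4.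
- Dakin-type oxidation (H2O2, catalytic (PhSe)2, CH2Cl2) gives (2R)-2-(2-{[tert-butyl(dimethyl)silyl]oxy}ethyl)-2,8-dimethyl-2H-chromen-6-yl formate F5, and methanolysis (K2CO3, MeOH) gives 21.
- No bond to C2 is broken on this path.

**Step 8 (proposed new method).** The most likely failure is that addition of the hindered tertiary hydroxyl to the carbene carbon is slower than the thermal decomposition of 18, so that 12 is recovered and no 19 forms; acetic acid set free may also promote ionisation of the product. The fallback uses known reactions, sets out from epoxy chloride 6 and returns at 22, bypassing chromium.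
- 6 is fragmented as in step 4 but quenched with NH4Cl to give (3R)-5-{[tert-butyl(dimethyl)silyl]oxy}-3-methylpent-1-yn-3-ol F6.
- Deprotonation of F6 (KN(SiMe3)2, DMF) and nucleophilic aromatic substitution on 4-fluoro-3-methylbenzaldehyde give 4-{[(3R)-5-{[tert-butyl(dimethyl)silyl]oxy}-3-methylpent-1-yn-3-yl]oxy}-3-methylbenzaldehyde F7, with the C–O bond of the carbinol intact.
- Dakin-type oxidation (mCPBA, CH2Cl2) gives 4-{[(3R)-5-{[tert-butyl(dimethyl)silyl]oxy}-3-methylpent-1-yn-3-yl]oxy}-3-methylphenyl formate F8, and methanolysis (K2CO3, MeOH) gives 4-{[(3R)-5-{[tert-butyl(dimethyl)silyl]oxy}-3-methylpent-1-yn-3-yl]oxy}-3-methylphenol F9.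
- Silylation (iPr3SiCl, imidazole) gives tert-butyl(dimethyl){[(3R)-3-methyl-3-(2-methyl-4-{[tri(propan-2-yl)silyl]oxy}phenoxy)pent-4-yn-1-yl]oxy}silane F10.
- Ph3PAuNTf2 (2 mol %, CH2Cl2, rt) closes the pyran by 6-endo hydroarylation at the only free ortho carbon to give 22.

**Step 20.** Zinc insertion into the β-branched iodide may be sluggish, the zinc reagent 42 may be protonated, or β-hydride elimination at palladium may give reduced chain instead of coupling. The fallback sets out from 24 and returns at 43 by a B-alkyl Suzuki–Miyaura coupling.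
- Iodine–lithium exchange (t-BuLi, Et2O, −78 °C) gives {2-[(2R)-2,8-dimethyl-6-{[tri(propan-2-yl)silyl]oxy}-2H-chromen-2-yl]ethyl}lithium F11.
- F11 is trapped with 9-methoxy-9-borabicyclo[3.3.1]nonane as the lithium B-alkyl-B-methoxy borate F12.
- F12 is coupled with 41 (Pd(dppf)Cl2, AsPh3, K3PO4, DMF/H2O, rt) to give 43.

**Step 18.** Bromide 37 may undergo elimination, or the hindered enolate 38 may alkylate slowly, so that 36 is recovered. The fallback sets out from 33 and returns at 39 by reversing the order of the two C–C bond formations.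
- The dilithiated acid 34 is alkylated with 37 (THF/HMPA) to give 6-methyl-2-(phenylsulfanyl)hept-5-enoic acid F13.
- F13 is deprotonated twice (LiN(iPr)2) and opens epoxide 32 to give (4R,6E)-4-hydroxy-7-iodo-6-methyl-2-(4-methylpent-3-en-1-yl)-2-(phenylsulfanyl)hept-6-enoic acid F14.
- F14 lactonises with TsOH to give 39.

## Further compounds

F1 | step 9 | 2-(4-fluoro-3-methylphenyl)-1,3-dioxolane | Cc1cc(C2OCCO2)ccc1F
F2 | step 9 | (2-fluoro-5-formyl-3-methylphenyl)boronic acid | OB(O)c1cc(C=O)cc(C)c1F
F3 | step 9 | 4-fluoro-3-[(1Z,3R)-5-{[tert-butyl(dimethyl)silyl]oxy}-3-hydroxy-3-methylpent-1-en-1-yl]-5-methylbenzaldehyde | CC(C)(C)[Si](C)(C)OCC[C@](O)(C)/C=C\c1cc(C=O)cc(C)c1F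
F4 | step 9 | (2R)-2-(2-{[tert-butyl(dimethyl)silyl]oxy}ethyl)-2,8-dimethyl-2H-chromene-6-carbaldehyde | CC(C)(C)[Si](C)(C)OCC[C@]2(C)C=Cc3cc(C=O)cc(C)c3O2
F5 | step 9 | (2R)-2-(2-{[tert-butyl(dimethyl)silyl]oxy}ethyl)-2,8-dimethyl-2H-chromen-6-yl formate | CC(C)(C)[Si](C)(C)OCC[C@]2(C)C=Cc3cc(OC=O)cc(C)c3O2
F6 | step 8 | (3R)-5-{[tert-butyl(dimethyl)silyl]oxy}-3-methylpent-1-yn-3-ol | CC(C)(C)[Si](C)(C)OCC[C@](O)(C)C#C
F7 | step 8 | 4-{[(3R)-5-{[tert-butyl(dimethyl)silyl]oxy}-3-methylpent-1-yn-3-yl]oxy}-3-methylbenzaldehyde | CC(C)(C)[Si](C)(C)OCC[C@](Oc1ccc(C=O)cc1C)(C)C#C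
F8 | step 8 | 4-{[(3R)-5-{[tert-butyl(dimethyl)silyl]oxy}-3-methylpent-1-yn-3-yl]oxy}-3-methylphenyl formate | CC(C)(C)[Si](C)(C)OCC[C@](Oc1ccc(OC=O)cc1C)(C)C#C
F9 | step 8 | 4-{[(3R)-5-{[tert-butyl(dimethyl)silyl]oxy}-3-methylpent-1-yn-3-yl]oxy}-3-methylphenol | CC(C)(C)[Si](C)(C)OCC[C@](Oc1ccc(O)cc1C)(C)C#C
F10 | step 8 | tert-butyl(dimethyl){[(3R)-3-methyl-3-(2-methyl-4-{[tri(propan-2-yl)silyl]oxy}phenoxy)pent-4-yn-1-yl]oxy}silane | CC(C)(C)[Si](C)(C)OCC[C@](Oc1ccc(O[Si](C(C)C)(C(C)C)C(C)C)cc1C)(C)C#C
F11 | step 20 | {2-[(2R)-2,8-dimethyl-6-{[tri(propan-2-yl)silyl]oxy}-2H-chromen-2-yl]ethyl}lithium | [Li]CC[C@]2(C)C=Cc3cc(O[Si](C(C)C)(C(C)C)C(C)C)cc(C)c3O2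
F12 | step 20 | lithium 9-{2-[(2R)-2,8-dimethyl-6-{[tri(propan-2-yl)silyl]oxy}-2H-chromen-2-yl]ethyl}-9-methoxy-9-boranuidabicyclo[3.3.1]nonane | [Li+].CO[B-]1(CC[C@]2(C)C=Cc3cc(O[Si](C(C)C)(C(C)C)C(C)C)cc(C)c3O2)C4CCCC1CCC4
F13 | step 18 | 6-methyl-2-(phenylsulfanyl)hept-5-enoic acid | CC(C)=CCCC(Sc1ccccc1)C(=O)O
F14 | step 18 | (4R,6E)-4-hydroxy-7-iodo-6-methyl-2-(4-methylpent-3-en-1-yl)-2-(phenylsulfanyl)hept-6-enoic acid | CC(C)=CCCC(Sc1ccccc1)(C[C@H](O)C/C(C)=C/I)C(=O)O
A1 | alternative 1 | 2-{(2S,3S)-3-[2-hydroxy-3-methyl-5-{[tri(propan-2-yl)silyl]oxy}benzyl]-2-methyloxiran-2-yl}ethyl 2,2-dimethylpropanoate | CC(C)(C)C(=O)OCC[C@]1(C)O[C@H]1Cc1cc(O[Si](C(C)C)(C(C)C)C(C)C)cc(C)c1O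
A2 | alternative 1 | 2-[(2R,3S)-3-hydroxy-2,8-dimethyl-6-{[tri(propan-2-yl)silyl]oxy}-3,4-dihydro-2H-chromen-2-yl]ethyl 2,2-dimethylpropanoate | CC(C)(C)C(=O)OCC[C@]2(C)[C@@H](O)Cc3cc(O[Si](C(C)C)(C(C)C)C(C)C)cc(C)c3O2
A3 | alternative 2 | axially chiral (6E)-9-[(2R)-6-{[tert-butyl(dimethyl)silyl]oxy}-2,8-dimethyl-2H-chromen-2-yl]-6-methyl-2-(4-methylpent-3-en-1-yl)nona-2,3,6-trienoic acid | CC(C)=CCCC(C(=O)O)=[C@@]=C([H])C/C(C)=C/CC[C@]2(C)C=Cc3cc(O[Si](C)(C)C(C)(C)C)cc(C)c3O2
A4 | alternative 2 | 2'-epi-tuberatolide B tert-butyldimethylsilyl ether | CC(C)=CCCC1=C[C@@H](C/C(C)=C/CC[C@]2(C)C=Cc3cc(O[Si](C)(C)C(C)(C)C)cc(C)c3O2)OC1=O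
A5 | alternative 3 | tert-butyl(dimethyl){[(3R)-3-methyl-3-(2-methyl-4-{[tri(propan-2-yl)silyl]oxy}phenoxy)pent-4-yn-1-yl]oxy}silane (identical with F10) | CC(C)(C)[Si](C)(C)OCC[C@](Oc1ccc(O[Si](C(C)C)(C(C)C)C(C)C)cc1C)(C)C#C
A6 | alternative 3 | tert-butyl(dimethyl){2-[(2R)-2,8-dimethyl-6-{[tri(propan-2-yl)silyl]oxy}-2H-chromen-2-yl]ethoxy}silane (identical with 22) | CC(C)(C)[Si](C)(C)OCC[C@]2(C)C=Cc3cc(O[Si](C(C)C)(C(C)C)C(C)C)cc(C)c3O2
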